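**Retrosynthetic overview**

1. The target is a (2S)-flavanone. It is reached by global desilylation, and the (E)-4-hydroxy-3-methylbut-2-enyl chain comes from an 8-allyl group by cross-metathesis with methacrolein followed by 1,2-reduction.
2. Ring C (the pyranone) is disconnected at C2–C3. The flavanone is the O-to-C rearranged isomer of a cyclic vinyl acetal (a 2-aryl-4-methylene-1,3-benzodioxine), so a catalytic asymmetric Petasis–Ferrier-type rearrangement closes ring C and sets C2 in one operation.
3. Enabling feature: C2 sits at the acetal oxidation level between O1 and ring B, whose para oxygen (O4') stabilises a cation at C2. C3–C4 is the enol of the ring A aryl ketone held ortho to O1. Ionising the acetal therefore creates electrophile and nucleophile in one ion pair.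
4. The vinyl acetal comes from the acylal (1,3-benzodioxin-4-one) by Petasis methylenation. The acylal is the condensation product of a salicylic acid (from methyl 2,4-dihydroxybenzoate by O-allylation and Claisen rearrangement) with silylated 3,4-dihydroxybenzaldehyde.
5. Ring order: rings A and B are bought; a temporary dioxinone ring is made in step 6; ring C is closed in step 8.

Key step: step 8

Assumption: for the new substrate class of step 8 the sense of induction cannot be predicted with confidence. The acid enantiomer that a test run shows to lead to the 2S series is the one used.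

**Route**

Step 1
Reactants: 1 methyl 2,4-dihydroxybenzoate
Product: 2 methyl 4-(allyloxy)-2-hydroxybenzoate
Conditions: allyl bromide, K2CO3, acetone, reflux
Reagents that add atoms: allyl bromide, C=CCBr
Why: Williamson etherification; the 2-OH is hydrogen-bonded to the ester carbonyl, so K2CO3 in acetone should alkylate only the 4-OH.

Step 2
Reactants: 2 methyl 4-(allyloxy)-2-hydroxybenzoate
Product: 4 methyl 3-allyl-2,4-dihydroxybenzoate, via Claisen dienone 3 (not isolated)
Conditions: N,N-diethylaniline, 200 °C, argon
Reagents that add atoms: none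
Why: Aromatic Claisen rearrangement followed by tautomerisation of dienone 3; the chelated salicylate raises the double-bond character of C3–C4, so migration to C3 between the two oxygens should be favoured over C5.

Step 3
Reactants: 4 methyl 3-allyl-2,4-dihydroxybenzoate
Product: 5 3-allyl-2,4-dihydroxybenzoic acid
Conditions: 2 M NaOH, MeOH, 60 °C; then 1 M HCl, 0 °C
Reagents that add atoms: sodium hydroxide, [Na+].[OH-]
Why: Ester saponification; acidification in the cold should avoid decarboxylation of the electron-rich hydroxy acid.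

Step 4
Reactants: 5 3-allyl-2,4-dihydroxybenzoic acid
Product: 7 3-allyl-2-hydroxy-4-(triisopropylsilyloxy)benzoic acid, via bis(triisopropylsilyl) derivative 6 (not isolated)
Conditions: TIPSCl (2.3 equiv), imidazole, DMF, rt; then K2CO3, MeOH/H2O, 0 °C; 1 M HCl work-up
Reagents that add atoms: triisopropylsilyl chloride, CC(C)[Si](Cl)(C(C)C)C(C)C
Why: Silylation of the free 4-OH and the acid while the chelated, flanked 2-OH stays free, followed by selective solvolysis of the much more labile silyl ester.

Step 5
Reactants: 8 3,4-dihydroxybenzaldehyde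
Product: 9 3,4-bis(tert-butyldimethylsilyloxy)benzaldehyde
Conditions: TBSCl (2.3 equiv), imidazole, DMF, rt
Reagents that add atoms: tert-butyldimethylsilyl chloride, CC(C)(C)[Si](C)(C)Cl
Why: Standard silyl ether formation on both phenols under imidazole catalysis.

Step 6
Reactants: 7 3-allyl-2-hydroxy-4-(triisopropylsilyloxy)benzoic acid; 9 3,4-bis(tert-butyldimethylsilyloxy)benzaldehyde
Product: 11 8-allyl-2-[3,4-bis(tert-butyldimethylsilyloxy)phenyl]-7-(triisopropylsilyloxy)-4H-1,3-benzodioxin-4-one (racemic), via bis(trimethylsilyl) derivative 10 (not isolated)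
Conditions: BSA, CH2Cl2, rt; then 9, TMSOTf (15 mol%), −78 to −30 °C; Et3N quench
Reagents that add atoms: N,O-bis(trimethylsilyl)acetamide, CC(=N[Si](C)(C)C)O[Si](C)(C)C (its silyl groups appear only in intermediate 10)
Why: Silyl-mediated acetalisation as used for 1,3-dioxan-4-ones from bis-silylated hydroxy acids and aldehydes; TMSOTf activates the aldehyde and the aryl silyl ether and silyl ester close the six-membered acylal with loss of hexamethyldisiloxane, the racemic acetal centre being erased later in step 8.

Step 7
Reactants: 11 8-allyl-2-[3,4-bis(tert-butyldimethylsilyloxy)phenyl]-7-(triisopropylsilyloxy)-4H-1,3-benzodioxin-4-one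
Product: 12 8-allyl-2-[3,4-bis(tert-butyldimethylsilyloxy)phenyl]-4-methylene-7-(triisopropylsilyloxy)-4H-1,3-benzodioxine (racemic)
Conditions: Cp2TiMe2 (3 equiv), THF, 65 °C, dark; filtration through basic alumina
Reagents that add atoms: dimethyltitanocene Cp2TiMe2, [CH3-].[CH3-].[Ti+4].c1cc[cH-]c1.c1cc[cH-]c1
Why: Petasis methylenation of the lactone-type carbonyl through titanocene methylidene, a non-acidic and non-basic reagent that should spare the acylal, the silyl ethers and the allyl group, as in the methylenation of 1,3-dioxan-4-ones.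

Step 8
Reactants: 12 8-allyl-2-[3,4-bis(tert-butyldimethylsilyloxy)phenyl]-4-methylene-7-(triisopropylsilyloxy)-4H-1,3-benzodioxine
Product: 14 (2S)-8-allyl-2-[3,4-bis(tert-butyldimethylsilyloxy)phenyl]-7-(triisopropylsilyloxy)chroman-4-one, via oxocarbenium enol cation 13 (not isolated)
Conditions: 3,3'-bis(9-anthryl)-1,1'-binaphthyl-2,2'-diyl hydrogen phosphate (5 mol%, the enantiomer that delivers 2S), 5 Å MS, toluene, −20 °C to rt
Reagents that add atoms: none
Why: Proposed new method: the chiral phosphoric acid should protonate the enol-ether oxygen O3 of 12 and ionise the C2–O3 bond to the O-aryl oxocarbenium ion 13, which is stabilised by the para-silyloxy group of ring B and held to the chiral phosphate through its enol OH; the enol carbon then attacks C2, forming the C2–C3 bond, and proton loss gives the C4 ketone, so 12 isomerises to 14 with no atom lost. The closest known reaction types are the Lewis acid Petasis–Ferrier rearrangement of 4-methylene-1,3-dioxanes to tetrahydropyran-4-ones and the chiral phosphoric acid-catalysed Petasis–Ferrier-type rearrangements of aliphatic cyclic vinyl acetals and hemiaminal vinyl ethers; the benzo-fused acetal of an aryl ketone enol used here has not been shown. Ring C closes in a 6-(enolendo)-endo-trig mode while the temporary dioxine ring opens. C2 is set by the catalyst: the acetal centre of racemic 12 is erased in planar 13, and the binaphthyl phosphate bridging enol OH and cation should leave one face of the oxocarbenium carbon open, so both enantiomers of 12 should converge on 2S. The step needs C- rather than O-recombination and no reaction at the allyl group; O-recombination only regenerates 12 whereas C–C bond formation is irreversible, and the monosubstituted alkene is far less nucleophilic than the enol born in the same ion pair.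

Step 9
Reactants: 14 (2S)-8-allyl-2-[3,4-bis(tert-butyldimethylsilyloxy)phenyl]-7-(triisopropylsilyloxy)chroman-4-one
Product: 15 (2E)-4-[(2S)-2-[3,4-bis(tert-butyldimethylsilyloxy)phenyl]-4-oxo-7-(triisopropylsilyloxy)chroman-8-yl]-2-methylbut-2-enal
Conditions: second-generation Hoveyda–Grubbs catalyst (5 mol%), methacrolein (15 equiv), CH2Cl2, 40 °C
Reagents that add atoms: methacrolein, CC(=C)C=O
Why: Olefin cross-metathesis of the terminal alkene with an excess of the electron-poor 1,1-disubstituted partner; the trisubstituted enal should form as the thermodynamically preferred E isomer, and the flavanone is inert under these neutral conditions.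

Step 10
Reactants: 15 (2E)-4-[(2S)-2-[3,4-bis(tert-butyldimethylsilyloxy)phenyl]-4-oxo-7-(triisopropylsilyloxy)chroman-8-yl]-2-methylbut-2-enal
Product: 16 (2S)-2-[3,4-bis(tert-butyldimethylsilyloxy)phenyl]-8-[(2E)-4-hydroxy-3-methylbut-2-en-1-yl]-7-(triisopropylsilyloxy)chroman-4-one
Conditions: NaBH4, CeCl3·7H2O, MeOH/THF, −78 °C
Reagents that add atoms: none
Why: Luche 1,2-reduction; the enal is far more electrophilic than the C4 aryl ketone, which is deactivated by the O1 and O7 donors, so the aldehyde should be reduced selectively with the alkene geometry and C2 untouched.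

Step 11
Reactants: 16 (2S)-2-[3,4-bis(tert-butyldimethylsilyloxy)phenyl]-8-[(2E)-4-hydroxy-3-methylbut-2-en-1-yl]-7-(triisopropylsilyloxy)chroman-4-one
Product: 17 (2S)-2-(3,4-dihydroxyphenyl)-7-hydroxy-8-[(2E)-4-hydroxy-3-methylbut-2-en-1-yl]chroman-4-one
Conditions: TBAF/AcOH (1:1.1, 3.3 equiv), THF, 0 °C
Reagents that add atoms: none
Why: Fluoride-mediated cleavage of the three aryl silyl ethers; the acetic acid buffer keeps the phenols protonated, so base-induced ring opening of the flavanone to the chalcone (the racemisation path) should be avoided.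

**Compound list**

1 | methyl 2,4-dihydroxybenzoate | COC(=O)c1ccc(O)cc1O | starting material
2 | methyl 4-(allyloxy)-2-hydroxybenzoate | COC(=O)c1ccc(OCC=C)cc1O | intermediate
3 | methyl 3-allyl-2-hydroxy-4-oxocyclohexa-1,5-diene-1-carboxylate (Claisen dienone) | COC(=O)C1=C(O)C(CC=C)C(=O)C=C1 | intermediate
4 | methyl 3-allyl-2,4-dihydroxybenzoate | COC(=O)c1ccc(O)c(CC=C)c1O | intermediate
5 | 3-allyl-2,4-dihydroxybenzoic acid | OC(=O)c1ccc(O)c(CC=C)c1O | intermediate
6 | triisopropylsilyl 3-allyl-2-hydroxy-4-(triisopropylsilyloxy)benzoate | CC(C)[Si](C(C)C)(C(C)C)OC(=O)c1ccc(O[Si](C(C)C)(C(C)C)C(C)C)c(CC=C)c1O | intermediate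
7 | 3-allyl-2-hydroxy-4-(triisopropylsilyloxy)benzoic acid | OC(=O)c1ccc(O[Si](C(C)C)(C(C)C)C(C)C)c(CC=C)c1O | intermediate
8 | 3,4-dihydroxybenzaldehyde | O=Cc1ccc(O)c(O)c1 | starting material
9 | 3,4-bis(tert-butyldimethylsilyloxy)benzaldehyde | O=Cc1ccc(O[Si](C)(C)C(C)(C)C)c(O[Si](C)(C)C(C)(C)C)c1 | intermediate
10 | trimethylsilyl 3-allyl-4-(triisopropylsilyloxy)-2-(trimethylsilyloxy)benzoate | C[Si](C)(C)OC(=O)c1ccc(O[Si](C(C)C)(C(C)C)C(C)C)c(CC=C)c1O[Si](C)(C)C | intermediate
11 | 8-allyl-2-[3,4-bis(tert-butyldimethylsilyloxy)phenyl]-7-(triisopropylsilyloxy)-4H-1,3-benzodioxin-4-one (racemic) | O=C1OC(c2ccc(O[Si](C)(C)C(C)(C)C)c(O[Si](C)(C)C(C)(C)C)c2)Oc2c(CC=C)c(O[Si](C(C)C)(C(C)C)C(C)C)ccc12 | intermediate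
12 | 8-allyl-2-[3,4-bis(tert-butyldimethylsilyloxy)phenyl]-4-methylene-7-(triisopropylsilyloxy)-4H-1,3-benzodioxine (racemic) | C=C1OC(c2ccc(O[Si](C)(C)C(C)(C)C)c(O[Si](C)(C)C(C)(C)C)c2)Oc2c(CC=C)c(O[Si](C(C)C)(C(C)C)C(C)C)ccc12 | intermediate
13 | ring-opened O-aryl oxocarbenium ion carrying the ketone enol (paired with the catalyst anion) | C=C(O)c1ccc(O[Si](C(C)C)(C(C)C)C(C)C)c(CC=C)c1[O+]=Cc1ccc(O[Si](C)(C)C(C)(C)C)c(O[Si](C)(C)C(C)(C)C)c1 | intermediate
14 | (2S)-8-allyl-2-[3,4-bis(tert-butyldimethylsilyloxy)phenyl]-7-(triisopropylsilyloxy)chroman-4-one | C=CCc1c(O[Si](C(C)C)(C(C)C)C(C)C)ccc2c1O[C@H](c1ccc(O[Si](C)(C)C(C)(C)C)c(O[Si](C)(C)C(C)(C)C)c1)CC2=O | intermediate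
15 | (2E)-4-[(2S)-2-[3,4-bis(tert-butyldimethylsilyloxy)phenyl]-4-oxo-7-(triisopropylsilyloxy)chroman-8-yl]-2-methylbut-2-enal | C/C(C=O)=C\Cc1c(O[Si](C(C)C)(C(C)C)C(C)C)ccc2c1O[C@H](c1ccc(O[Si](C)(C)C(C)(C)C)c(O[Si](C)(C)C(C)(C)C)c1)CC2=O | intermediate
16 | (2S)-2-[3,4-bis(tert-butyldimethylsilyloxy)phenyl]-8-[(2E)-4-hydroxy-3-methylbut-2-en-1-yl]-7-(triisopropylsilyloxy)chroman-4-one | C/C(CO)=C\Cc1c(O[Si](C(C)C)(C(C)C)C(C)C)ccc2c1O[C@H](c1ccc(O[Si](C)(C)C(C)(C)C)c(O[Si](C)(C)C(C)(C)C)c1)CC2=O | intermediate
17 | (2S)-2-(3,4-dihydroxyphenyl)-7-hydroxy-8-[(2E)-4-hydroxy-3-methylbut-2-en-1-yl]chroman-4-one | C/C(=C\Cc1c(O)ccc2c1O[C@H](c1ccc(O)c(O)c1)CC2=O)CO | target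

**Step count and risks**

Total step count: 11. Longest linear sequence: 10 steps (steps 1–4 and 6–11, from methyl 2,4-dihydroxybenzoate); step 5 is a one-step branch.

Steps most likely to fail:

1. Step 8 (proposed new method). The ion pair may collapse before the chiral anion has organised it, so that the configuration of the racemic acetal is partly carried through and the enantioselectivity is low. The enol ether may also be protonated at carbon and hydrolysed by traces of water, or the product may slowly re-ionise at C2–O1 under the acid and erode. The fallback uses known chemistry, sets out from 7 and returns at 14. Acid 7 is treated with MeLi (3.5 equiv, THF, −78 to 0 °C) to give the methyl ketone 1-[3-allyl-2-hydroxy-4-(triisopropylsilyloxy)phenyl]ethanone F1. Heating with N,N-dimethylformamide dimethyl acetal gives the enaminone (2E)-1-[3-allyl-2-hydroxy-4-(triisopropylsilyloxy)phenyl]-3-(dimethylamino)prop-2-en-1-one F2, which closes under mild acid (cat. TsOH, toluene, 60 °C) to the chromone 8-allyl-7-(triisopropylsilyloxy)-4H-chromen-4-one F3. Commercial 4-bromobenzene-1,2-diol is silylated to 4-bromo-1,2-bis(tert-butyldimethylsilyloxy)benzene F4 and converted by bromine–lithium exchange (n-BuLi) and B(OiPr)3 into [3,4-bis(tert-butyldimethylsilyloxy)phenyl]boronic acid F5. Enantioselective conjugate addition of F5 to F3 with Pd(OCOCF3)2 and (R)-4-tert-butyl-2-(pyridin-2-yl)-4,5-dihydrooxazole (the ligand antipode expected to lead to the 2S series; NH4PF6, water, 1,2-dichloroethane, 60 °C), a known route from chromones to flavanones, should then deliver 14.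

2. Step 6. The chelated, doubly flanked aryl silyl ether may add too slowly to the activated aldehyde, or the electron-rich acylal may re-ionise and fall back to its components during quench and chromatography. The fallback sets out from 9 and 7 and returns at 11. Aldehyde 9 is converted with HC(OMe)3 and cat. PPTS in MeOH into the dimethyl acetal 4-(dimethoxymethyl)-1,2-bis(tert-butyldimethylsilyloxy)benzene F6. Transacetalisation of F6 with the free hydroxy acid 7 (cat. PPTS, toluene, 60 °C, methanol removed continuously over 5 Å sieves) then closes the acylal under thermodynamic control instead of by silyl transfer at low temperature.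

3. Step 10. Hydride may also be delivered to the C4 ketone (over-reduction to the flavan-4-ol) or in a 1,4-sense to the enal. The fallback sets out from 14 and returns at 17 without passing through an aldehyde. Cross-metathesis of 14 with the already reduced partner tert-butyldimethyl[(2-methylprop-2-en-1-yl)oxy]silane (second-generation Hoveyda–Grubbs catalyst, CH2Cl2, 40 °C) should give an E/Z mixture, from which the E isomer (2S)-2-[3,4-bis(tert-butyldimethylsilyloxy)phenyl]-8-[(2E)-4-(tert-butyldimethylsilyloxy)-3-methylbut-2-en-1-yl]-7-(triisopropylsilyloxy)chroman-4-one F7 is separated. F7 is then desilylated under the conditions of step 11 to give 17.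

Further compounds
F1 | step 8 | 1-[3-allyl-2-hydroxy-4-(triisopropylsilyloxy)phenyl]ethanone | CC(=O)c1ccc(O[Si](C(C)C)(C(C)C)C(C)C)c(CC=C)c1O
F2 | step 8 | (2E)-1-[3-allyl-2-hydroxy-4-(triisopropylsilyloxy)phenyl]-3-(dimethylamino)prop-2-en-1-one | CN(C)/C=C/C(=O)c1ccc(O[Si](C(C)C)(C(C)C)C(C)C)c(CC=C)c1O
F3 | step 8 | 8-allyl-7-(triisopropylsilyloxy)-4H-chromen-4-one | O=c1ccoc2c(CC=C)c(O[Si](C(C)C)(C(C)C)C(C)C)ccc12
F4 | step 8 | 4-bromo-1,2-bis(tert-butyldimethylsilyloxy)benzene | Brc1ccc(O[Si](C)(C)C(C)(C)C)c(O[Si](C)(C)C(C)(C)C)c1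
F5 | step 8 | [3,4-bis(tert-butyldimethylsilyloxy)phenyl]boronic acid | OB(O)c1ccc(O[Si](C)(C)C(C)(C)C)c(O[Si](C)(C)C(C)(C)C)c1
F6 | step 6 | 4-(dimethoxymethyl)-1,2-bis(tert-butyldimethylsilyloxy)benzene | COC(OC)c1ccc(O[Si](C)(C)C(C)(C)C)c(O[Si](C)(C)C(C)(C)C)c1
F7 | step 10 | (2S)-2-[3,4-bis(tert-butyldimethylsilyloxy)phenyl]-8-[(2E)-4-(tert-butyldimethylsilyloxy)-3-methylbut-2-en-1-yl]-7-(triisopropylsilyloxy)chroman-4-one | C/C(CO[Si](C)(C)C(C)(C)C)=C\Cc1c(O[Si](C(C)C)(C(C)C)C(C)C)ccc2c1O[C@H](c1ccc(O[Si](C)(C)C(C)(C)C)c(O[Si](C)(C)C(C)(C)C)c1)CC2=O
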